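Compound numbers used throughout: **1** 3,4,5-trimethoxyphenol, **2** the salicylaldehyde made from it, **3** 4-acetoxy-3-methoxystyrene, **4** and **5** the acetal and ortho-quinone methide formed in the flask, **6** the cycloadduct, **7** the flavanone acetate, **8** agecorynin E. Flavonoid numbering (O1, C2, C3, C4, C4a, C5–C8, C8a; rings A, B, C) is used for all atoms.

## The problem

Agecorynin E (8) is (2S)-2-(4-hydroxy-3-methoxyphenyl)-5,6,7-trimethoxychroman-4-one. A very electron-rich ring A (methoxyls at C5, C6 and C7, one free position at C8) is fused to the dihydropyranone ring C, which carries the guaiacyl ring B at C2. The only stereocentre is C2, a benzylic carbon bonded to O1 and β to the C4 carbonyl. Nothing in the molecule can control it, so it must be set by a catalyst or relayed from a temporary centre that is later removed. The centre is fragile: base opens ring C by retro-oxa-Michael reaction to the 2'-hydroxychalcone, and a free 4'-hydroxyl makes loss of O1 from C2 easier still (quinone methide pathway). Ketone and free phenol should therefore coexist only at the very end and never under basic conditions. Ring A is prone to oxidation and to electrophilic attack at C8, and four methoxyls must be kept distinct from one phenol, so the methoxyls are best bought with the arene and the phenol carried in protected form. The enabling feature is that O1–C8a=C4a–C4 of ring C is the heterodiene of an ortho-quinone methide of ring A, while C2–C3 with its aryl group is the double bond of a 4-vinylguaiacol. C4 is then the carbon of a salicylaldehyde, and its oxidation level can ride through the ring-forming step as a methoxyl from the aldehyde acetal. One cycloaddition can thus form C3–C4 and O1–C2, close ring C and set C2.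

## Retrosynthesis

**8 from 7.** No skeletal bond is cut; the 4'-hydroxyl of 8 is masked as the acetate in 7. An acetate is preferred to a benzyl or silyl ether for three reasons. It withdraws electron density from ring B, so the O1–C2 bond resists ionisation and C2–H resists oxidants in every earlier step. It falls to acid-catalysed methanolysis, under which a flavanone does not open. And it leaves the styrene partner less prone to cationic polymerisation. The forward step must cleave an aryl ester without base.

**7 from 6.** The C4 carbonyl is traced to the C4 methyl ether of the 2,4-cis flavan 6; again no skeletal bond is cut. The neighbouring choice, a flavan without a C4 substituent, would need a benzylic C–H oxidation that has to choose between C2–H and C4–H. In 6 the C4–H is by far the most hydridic position (benzylic to a 2,4,6-oxygenated ring and α to a methoxyl), so a quinone oxidant should find it selectively. The temporary C4 stereocentre disappears here, so only C2 of 6 needs to be right. The forward step needs an oxidant that spares C2–H, ring A and the acetate.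

**6 from 2 and 3.** C3–C4 and O1–C2 are cut together, which maps ring C onto quinone methide 5 and styrene 3; 5 comes from aldehyde 2 through acetal 4 and trimethyl orthoformate. The single-bond cuts nearby are weaker. Cutting O1–C2 alone leads to a chalcone whose oxa-Michael closure is reversible and hard to make enantioselective without an extra activating group. Cutting C2–aryl requires a preformed chromone and a conjugate arylation next to the peri methoxyl. The double cut divides 6 into two halves of similar size, one bought and one a single step from commerce, and removes the ring and both stereocentres at once. The forward step needs an acid that generates 5 from 2 and also decides which face of 3 bonds to O1; regiochemistry is given by polarity.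

**2 from 1.** The C4a–C4 bond (the formyl group) is cut. Phenol 1 already carries the three methoxyls in the right places, and its two ortho positions are equivalent, so ortho-formylation can give only 2. A magnesium-mediated ortho-specific formylation is preferred to Vilsmeier or Reimer–Tiemann conditions, which risk O-formylation or poor conversion. Styrene 3 is bought.

## Roads not taken

**Alternative 1:** The cut lies in ring A (C4a–C5, C5–C6 and C8–C8a). Irradiation of 1-diazo-3,4-dimethoxybut-3-en-2-one A1 would give, by Wolff rearrangement, the vinylketene A2. A2 adds to the chiral siloxyalkyne A3 by [2+2] addition, 4π opening, 6π closure and tautomerisation to the pentasubstituted phenol A4. In A4 the free hydroxyl is the future C5 oxygen, the silyloxy oxygen the future O1 and the silylated carbinol the future C2.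
- Merits: complete regiocontrol over a crowded arene, and a stereocentre that comes from a well-understood asymmetric ketone reduction.
- Weak points: ring A with exactly this oxygenation is an article of commerce as 1, so the annulation rebuilds what can be bought. A1 is a sensitive polyoxygenated diazo compound and A3 needs its own multistep preparation. After A4 the sequence must still methylate, remove two silyl groups, close ring C by inversion at an electron-rich benzylic alcohol (where SN1 leakage erodes the configuration), oxidise C4–H of a flavan with no substituent to guide the oxidant, and debenzylate.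
- Comparison: in stereochemical certainty this road is better, because every stereo-determining reaction is known. The chosen plan sets against that its length (four steps against well over ten), a C4 position already marked for oxidation, and a fallback that restores enantiopurity by known chemistry.

**Alternative 2:** The cut is C3=C4. The diene A5, an aryl 1-arylallyl ether with a 1-(silyloxy)vinyl group on C4a, would be closed by ring-closing metathesis with the second-generation Grubbs catalyst to the cyclic silyl enol ether A6, whose hydrolysis leads to 7.
- Merits: metathesis onto a silyl enol ether is a known reaction type. C4 arrives at the ketone level with no oxidant near ring A. C2 is set before the ring closes and takes no part in the closure. Branched-selective asymmetric allylic etherification (for instance with [Ir(cod)Cl]2 and a phosphoramidite) is an established route to such ethers.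
- Weak points: the phenol to be etherified is ortho-acylated, hydrogen-bonded and flanked by a methoxyl, and so a poor nucleophile. Enol silylation must avoid strong base, because C2–H of A5 is allylic, benzylic and α to oxygen (Wittig rearrangement). The metathesis must engage a 1,1-disubstituted electron-rich olefin wedged beside the C5 methoxyl. A6 is a 2-aryl-2H-chromene, a class that opens reversibly by 6π electrocyclic reaction, which would scramble C2 before hydrolysis.
- Comparison: the key step here is better precedented than the chosen one and converges on 7. The chosen plan offers in return about half the step count, no precious-metal catalysts, and formation of both ring bonds and the stereocentre in one operation.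

**Alternative 3:** The cut is O1–C8a. The anti-diol A7, with bromine on the future C8a, would cyclise through its C2 hydroxyl under Pd(OAc)2, 2-(di-tert-butylphosphino)-1,1'-binaphthyl and Cs2CO3 to the cis-flavan-4-ol A8. Oxidation at C4 and hydrogenolysis of the benzyl ether would finish at 8.
- Merits: both carbinol centres come from known aldol and directed-reduction chemistry. C2 is a spectator in the ring closure, since the new bond forms at an sp2 carbon. Palladium-catalysed intramolecular etherification with secondary alcohols is known.
- Weak points: A7 needs a brominated, fully substituted ring A, an enantioselective acetate-type aldol and an anti-selective reduction, roughly six steps before the key step. One of its two centres (C4) is built only to be oxidised. The aryl bromide is electron-rich and doubly ortho-substituted, so oxidative addition is slow. The palladium alkoxide of a secondary benzylic alcohol can undergo β-hydride elimination, giving ketone and reduced arene.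
- Comparison: stereochemical reliability is better than in the chosen plan. Both plans pass through a 2,4-cis flavan that is oxidised at C4; in the chosen plan that centre costs nothing, because it is a by-product of the cycloaddition. The chosen plan has brevity and convergence to set against the more certain stereocontrol of this road.

Key step: step 2

Assumptions (remarks on the chemistry):
- 4-Acetoxy-3-methoxystyrene (3) is treated as a purchasable, stabilised monomer.
- The sense of induction of the chiral acid cannot be derived from precedent. The enantiomer of the acid that favours the (2S) series is the one used.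
- Quinone methide 5 is drawn with (E) geometry. Because C4 is oxidised in step 3, the C4 configuration of 6 has no bearing on the target.

Step 1
Reactants: 1 3,4,5-trimethoxyphenol
Product: 2 2-hydroxy-4,5,6-trimethoxybenzaldehyde
Conditions: MgCl2 (1.5 equiv), Et3N (3.75 equiv), (CH2O)n (6.7 equiv), MeCN, reflux; then 1 M HCl
Reagents that add atoms: paraformaldehyde (as formaldehyde), C=O
Why: Casnati–Skattebøl ortho-formylation: the magnesium phenoxide directs hydroxymethylation to the ortho carbon and a second formaldehyde oxidises the benzylic alkoxide by hydride transfer. The two ortho positions of 1 are equivalent, so only one aldehyde can form.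

Step 2
Reactants: 2 2-hydroxy-4,5,6-trimethoxybenzaldehyde; 3 4-acetoxy-3-methoxystyrene (2-methoxy-4-vinylphenyl acetate)
Product: 6 (2S,4S)-2-(4-acetoxy-3-methoxyphenyl)-4,5,6,7-tetramethoxychroman (2,4-cis), via dimethyl acetal 4 (not isolated), via ortho-quinone methide 5 (not isolated)
Conditions: HC(OMe)3 (3 equiv), 3 (2 equiv), 3,3'-bis(2,4,6-triisopropylphenyl)-1,1'-binaphthyl-2,2'-diyl hydrogen phosphate (10 mol %, the enantiomer that furnishes the 2S flavan), 5 Å molecular sieves, toluene, −20 °C to rt
Reagents that add atoms: trimethyl orthoformate, COC(OC)OC
Why: Proposed new method: the chiral acid should turn 2 with the orthoformate into acetal 4 and then, by loss of methanol, into 5, held as a hydrogen-bonded or protonated (oxocarbenium–phenol) ion pair with the phosphate; the CH2 terminus of 3 attacks C4 and the developing benzylic cation is captured by O1, a polar, asynchronous inverse-demand hetero-Diels–Alder reaction. The closest known reaction types are the racemic acid-promoted union of salicylaldehydes, orthoformates and styrenes to 4-alkoxyflavans and chiral phosphoric acid catalysed [4+2] reactions of ortho-quinone methides made from ortho-hydroxybenzyl alcohols; new is their combination on an acetal-derived, methoxy-substituted quinone methide. Ring C closes in the [4+2] mode as a six-membered ring, C3–C4 first and O1–C2 second. C2 is under catalyst control: O1, which bonds to C2, is the atom that carries the phosphate, so the chiral pocket decides which enantiotopic face of the styrene is offered, and the (S) sense is needed. C4 follows from the geometry of approach (aryl endo on the (E) form of 5 gives 2,4-cis, hence 4S), but it is oxidised away in step 3, so only the C2 configuration must be secured and later epimerisation of the labile C4 methoxyl is harmless. Regiochemistry is secured by polarity, the nucleophilic terminus of 3 meeting the electrophilic C4. The acetoxy group keeps the C2 cation short-lived, so that closure precedes bond rotation, and keeps O1–C2 of 6 from re-ionising; the excess of 3 is there to outrun Friedel–Crafts capture of the cation by C8 of ring A.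

Step 3
Reactants: 6 (2S,4S)-2-(4-acetoxy-3-methoxyphenyl)-4,5,6,7-tetramethoxychroman
Product: 7 (2S)-2-(4-acetoxy-3-methoxyphenyl)-5,6,7-trimethoxychroman-4-one
Conditions: DDQ (1.2 equiv), CH2Cl2/pH 7 phosphate buffer (10:1), 0 °C to rt
Reagents that add atoms: water, O
Why: DDQ oxidation of an electron-rich benzylic methyl ether: hydride abstraction from C4–H, activated by the 2,4,6-oxygenated ring A and the methoxyl, gives an oxocarbenium ion that water converts into the ketone with release of methanol. C2–H sits on the acetoxy-deactivated ring B and is much less hydridic, so C2 is not touched; the new carbonyl then deactivates ring A against further oxidation.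

Step 4
Reactants: 7 (2S)-2-(4-acetoxy-3-methoxyphenyl)-5,6,7-trimethoxychroman-4-one
Product: 8 agecorynin E, (2S)-2-(4-hydroxy-3-methoxyphenyl)-5,6,7-trimethoxychroman-4-one
Conditions: HCl (1.25 M in MeOH), MeOH/CH2Cl2, 0 °C to rt
Reagents that add atoms: none
Why: Acid-catalysed transesterification of the aryl acetate to methyl acetate. Under acid the flavanone does not open to the chalcone, so C2 should keep its (S) configuration.

Compound list

1 | 3,4,5-trimethoxyphenol | COc1cc(O)cc(OC)c1OC | starting material
2 | 2-hydroxy-4,5,6-trimethoxybenzaldehyde | COc1cc(O)c(C=O)c(OC)c1OC | intermediate
3 | 4-acetoxy-3-methoxystyrene (2-methoxy-4-vinylphenyl acetate) | C=Cc1ccc(OC(C)=O)c(OC)c1 | starting material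
4 | 2-(dimethoxymethyl)-3,4,5-trimethoxyphenol (dimethyl acetal, formed in the flask) | COC(OC)c1c(O)cc(OC)c(OC)c1OC | intermediate
5 | (6E)-3,4,5-trimethoxy-6-(methoxymethylidene)cyclohexa-2,4-dien-1-one (ortho-quinone methide, formed in the flask) | CO/C=C1/C(=O)C=C(OC)C(OC)=C1OC | intermediate
6 | (2S,4S)-2-(4-acetoxy-3-methoxyphenyl)-4,5,6,7-tetramethoxychroman (2,4-cis) | COc1cc([C@@H]2C[C@H](OC)c3c(cc(OC)c(OC)c3OC)O2)ccc1OC(C)=O | intermediate
7 | (2S)-2-(4-acetoxy-3-methoxyphenyl)-5,6,7-trimethoxychroman-4-one | COc1cc([C@@H]2CC(=O)c3c(cc(OC)c(OC)c3OC)O2)ccc1OC(C)=O | intermediate
8 | agecorynin E, (2S)-2-(4-hydroxy-3-methoxyphenyl)-5,6,7-trimethoxychroman-4-one | COc1cc([C@@H]2CC(=O)c3c(cc(OC)c(OC)c3OC)O2)ccc1O | target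

Total step count: 4. Longest linear sequence: 4 steps (1 → 2 → 6 → 7 → 8); styrene 3 enters at step 2.

Steps least certain to work

**Step 2 (key step, proposed new method).**
- Most likely failure: poor discrimination between the two faces of the styrene. Styrene 3 has no hydrogen-bonding handle, so its orientation in the ion pair rests on steric fit alone.
- Stepwise closure after bond rotation would also erode the C2 configuration.
- The stabilised cation may instead be captured by C8 of ring A of another molecule (Friedel–Crafts oligomerisation), or turnover with the weak acid may be slow.
- Because the C4 methoxyl can epimerise, the diastereomer ratio of 6 says nothing about C2; enantiopurity would have to be assayed on 7.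
- Within the same approach, the more acidic N-triflyl-3,3'-bis(2,4,6-triisopropylphenyl)-1,1'-binaphthyl-2,2'-diyl phosphoramide, its enantiomer chosen for the (2S) series, is the first adjustment.

Fallback by known chemistry, setting out from 2 and 3 and returning at 7: the same union through 4 and 5 with an achiral acid such as (PhO)2P(O)OH or catalytic CF3SO3H should give racemic 2-(4-acetoxy-3-methoxyphenyl)-4,5,6,7-tetramethoxychroman F1. Oxidation with DDQ as in step 3 gives racemic 2-(4-acetoxy-3-methoxyphenyl)-5,6,7-trimethoxychroman-4-one F2. Kinetic resolution by Noyori-type transfer hydrogenation (RuCl(p-cymene)[(R,R)-TsNCH(Ph)CH(Ph)NH2], HCO2H/Et3N, EtOAc, rt, stopped near half conversion) should, by the usual sense of this catalyst family, reduce the (2R) ketone to (2R,4R)-2-(4-acetoxy-3-methoxyphenyl)-5,6,7-trimethoxychroman-4-ol F3 and leave the (2S) ketone, which is 7. The price is at most half of the material.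

**Step 3.**
- Most likely failure: hydride abstraction at C2–H in competition with C4–H, or dehydrogenation across C2–C3 towards the flavone. Either destroys the stereocentre.
- Oxidative degradation of ring A before the carbonyl is in place is also possible.

Fallback, setting out from 6 and returning at 7: dilute aqueous HCl in THF (0 °C to rt) exchanges the C4 methoxyl for hydroxyl through the same C4 cation, giving (2S)-2-(4-acetoxy-3-methoxyphenyl)-5,6,7-trimethoxychroman-4-ol F4 as a mixture of C4 epimers. Dess–Martin periodinane with NaHCO3 in CH2Cl2 then oxidises it to 7. This replaces hydride abstraction by solvolysis and alcohol oxidation.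

**Step 4.**
- Most likely failure: slow methanolysis that forces long exposure to acid, with partial loss of configuration at C2 through reversible ring opening once the 4'-hydroxyl is free.

Fallback, setting out from 6 and returning at 8, with a change of protecting group before the ketone exists:
- K2CO3 in MeOH at 0 °C removes the acetate at the flavan stage, where no chalcone pathway is open, giving 2-methoxy-4-[(2S,4S)-4,5,6,7-tetramethoxychroman-2-yl]phenol F5.
- TBSCl and imidazole in DMF give (2S,4S)-2-[4-(tert-butyldimethylsilyloxy)-3-methoxyphenyl]-4,5,6,7-tetramethoxychroman F6.
- DDQ as in step 3 gives (2S)-2-[4-(tert-butyldimethylsilyloxy)-3-methoxyphenyl]-5,6,7-trimethoxychroman-4-one F7.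
- Bu4NF buffered with AcOH in THF at 0 °C releases 8 within minutes under near-neutral conditions.

**Step 1.**
- Most likely failure: over-reaction of the very electron-rich phenol, by a second formylation at the other ortho position or by condensation of the hydroxymethyl stage with a second phenol.

Fallback, setting out from 1 and returning at 2: Rieche formylation (Cl2CHOMe, TiCl4, CH2Cl2, 0 °C; aqueous work-up), an electrophilic aromatic substitution directed ortho by titanium phenoxide chelation. It makes no compound beyond 1 and 2 (F0).

Further compounds

F1 | step 2 | racemic 2-(4-acetoxy-3-methoxyphenyl)-4,5,6,7-tetramethoxychroman (C4 epimers) | COc1cc(C2CC(OC)c3c(cc(OC)c(OC)c3OC)O2)ccc1OC(C)=O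
F2 | step 2 | racemic 2-(4-acetoxy-3-methoxyphenyl)-5,6,7-trimethoxychroman-4-one | COc1cc(C2CC(=O)c3c(cc(OC)c(OC)c3OC)O2)ccc1OC(C)=O
F3 | step 2 | (2R,4R)-2-(4-acetoxy-3-methoxyphenyl)-5,6,7-trimethoxychroman-4-ol (2,4-cis) | COc1cc([C@H]2C[C@@H](O)c3c(cc(OC)c(OC)c3OC)O2)ccc1OC(C)=O
F4 | step 3 | (2S)-2-(4-acetoxy-3-methoxyphenyl)-5,6,7-trimethoxychroman-4-ol (C4 epimers) | COc1cc([C@@H]2CC(O)c3c(cc(OC)c(OC)c3OC)O2)ccc1OC(C)=O
F5 | step 4 | 2-methoxy-4-[(2S,4S)-4,5,6,7-tetramethoxychroman-2-yl]phenol | COc1cc([C@@H]2C[C@H](OC)c3c(cc(OC)c(OC)c3OC)O2)ccc1O
F6 | step 4 | (2S,4S)-2-[4-(tert-butyldimethylsilyloxy)-3-methoxyphenyl]-4,5,6,7-tetramethoxychroman | COc1cc([C@@H]2C[C@H](OC)c3c(cc(OC)c(OC)c3OC)O2)ccc1O[Si](C)(C)C(C)(C)C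
F7 | step 4 | (2S)-2-[4-(tert-butyldimethylsilyloxy)-3-methoxyphenyl]-5,6,7-trimethoxychroman-4-one | COc1cc([C@@H]2CC(=O)c3c(cc(OC)c(OC)c3OC)O2)ccc1O[Si](C)(C)C(C)(C)C
F0 | step 1 | none | none
A1 | alternative 1 | 1-diazo-3,4-dimethoxybut-3-en-2-one | [N-]=[N+]=CC(=O)C(OC)=COC
A2 | alternative 1 | 3,4-dimethoxybuta-1,3-dien-1-one (vinylketene) | O=C=CC(OC)=COC
A3 | alternative 1 | triisopropyl{[(5R)-5-(4-benzyloxy-3-methoxyphenyl)-5-(tert-butyldimethylsilyloxy)pent-1-yn-1-yl]oxy}silane | CC(C)[Si](OC#CCC[C@@H](O[Si](C)(C)C(C)(C)C)c1ccc(OCc2ccccc2)c(OC)c1)(C(C)C)C(C)C
A4 | alternative 1 | (R)-2-[3-(4-benzyloxy-3-methoxyphenyl)-3-(tert-butyldimethylsilyloxy)propyl]-5,6-dimethoxy-3-(triisopropylsilyloxy)phenol | COc1cc(O[Si](C(C)C)(C(C)C)C(C)C)c(CC[C@@H](O[Si](C)(C)C(C)(C)C)c2ccc(OCc3ccccc3)c(OC)c2)c(O)c1OC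
A5 | alternative 2 | 4-[(1S)-1-{2-[1-(tert-butyldimethylsilyloxy)ethenyl]-3,4,5-trimethoxyphenoxy}prop-2-en-1-yl]-2-methoxyphenyl acetate | COc1cc([C@@H](Oc2cc(OC)c(OC)c(OC)c2C(=C)O[Si](C)(C)C(C)(C)C)C=C)ccc1OC(C)=O
A6 | alternative 2 | (S)-2-(4-acetoxy-3-methoxyphenyl)-4-(tert-butyldimethylsilyloxy)-5,6,7-trimethoxy-2H-chromene | COc1cc([C@@H]2C=C(O[Si](C)(C)C(C)(C)C)c3c(cc(OC)c(OC)c3OC)O2)ccc1OC(C)=O
A7 | alternative 3 | (1S,3S)-3-(4-benzyloxy-3-methoxyphenyl)-1-(6-bromo-2,3,4-trimethoxyphenyl)propane-1,3-diol (anti) | COc1cc([C@@H](O)C[C@H](O)c2c(Br)cc(OC)c(OC)c2OC)ccc1OCc1ccccc1
A8 | alternative 3 | (2S,4S)-2-(4-benzyloxy-3-methoxyphenyl)-5,6,7-trimethoxychroman-4-ol (2,4-cis) | COc1cc([C@@H]2C[C@H](O)c3c(cc(OC)c(OC)c3OC)O2)ccc1OCc1ccccc1
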